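Count the amounts first: each flask holds 6.4 mM free catalyst against 0.11 M starting material and, of the second substrate, 0.110 M, and the flasks differ in [impurity].

the same everywhere: starting material 0.11 M; free catalyst 6.4 mM

|  | second substrate | impurity | remark | time |
|---|---|---|---|---|
| north-east | 0.11 M | 1.3 mM | run made earlier |  |
| north | 0.11 M | 24 mM | run made earlier |  |
| zeta | 0.110 M | 1.2 mM |  | 1.5 h |
| alpha | 0.110 M | 2.0 mM |  | 1.5 h |
| gamma | 0.110 M | 4.0 mM |  | 1.5 h |
| beta | 0.110 M | 8.0 mM |  | 1.5 h |
| theta | 0.110 M | 20 mM |  | 1.5 h |

- north-east (time / min: target / %, starting material / %): 15.0: 46.7, 52.3; 30.0: 76.1, 23.9; 50.0: 93.8, 6.1; 60.0: 97.4, 2.8; 80.0: 98.9, 0.7; 90.0: 100.1, 0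
- north (time / min: target / %, starting material / %): 15.0: 1.7, 98.0; 30.0: 2.3, 98.3; 50.0: 2.2, 98.0; 60.0: 1.7, 98.1; 80.0: 1.8, 98.1; 90.0: 1.9, 97.8

(scatter of a reading: 0.3 percentage points)

- "hardly changes" means that all values lie within two and a half points (for a concentration: within two and a half percent of the largest)

- [target] at the end for zeta, alpha, gamma, beta, theta, in this order
- the shape of the row from first to last (falls all the way / falls, then rises / rises all the way / hardly changes / rises, then falls)

Read the north run: the target stands near 1.93% from the first reading on, so assume that impurity destroys free catalyst one for one. Both target-making and this destruction use free catalyst, so take it to cancel from their ratio: starting material lost over impurity lost equals s[starting material]/[impurity]. Here s, the selectivity factor, is the rate constant of target-making over that of destruction. Add this up while [impurity] falls from its charge Y to Y − C, with C the catalyst charge: the unchanged fraction of starting material is ((Y − C)/Y)^s. North gives s = 0.0629.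

Apply it where impurity exceeds catalyst: beta gives 0.0106 M and theta 0.00264 M. In the other flasks catalyst survives, so stretch the north-east curve by surviving catalyst times time. Gamma's 1.5 h then equals 42.4 min of north-east, and interpolating the logarithm between its neighbouring readings gives 0.0987 M. Alpha equals 77.6 min, so about 0.109 M, and zeta equals 91.8 min, so about 0.11 M.

The forecast gives 0.11 M, 0.108 M, 0.096 M, 0.005 M and 0.0025 M, shape falls all the way, and calls the beta burst “perhaps slightly larger with less excess”; my reckoning stands higher at gamma, with 0.0987 M, and at beta, with 0.0106 M.

The flask gives 0.110 M, 0.109 M, 0.0993 M, 0.0106 M and 0.00265 M: falls all the way.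

    catalyst intermediate B → free catalyst + second product (k = 0.0383 /s)
    starting material + free catalyst ⇌ catalyst intermediate A (K = 7.00 /M, k = 1.03 /M/s)
    catalyst intermediate A → free catalyst + target (k = 0.0501 /s)
    second substrate + free catalyst ⇌ catalyst intermediate B (K = 11.0 /M, k = 0.524 /M/s)
    free catalyst + impurity → spent catalyst (k = 4.12 /M/s)

Target made per catalyst destroyed, s[starting material]/[impurity], climbs in beta from 0.865 to 3.91 at 1.50 h, higher than theta's 0.497 at that time. With spent catalyst at 100% in beta, its target stands at 9.68% after 1.50 h and at 9.68% after 15.0 h.

The readings come from a simulation from invented constants; scatter was added.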